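**Strategy**

Ring B is disconnected at both of its dioxin C–O bonds. Rings are lettered A (phenoxy on the dioxin side), B, C (shared by dioxin and furan), D and E (phenoxy on the furan side). In ring B the oxygens on B1 (carrying ring A) and B4 (free OH) sit para to each other, each next to one dioxin carbon (B6, B5); this 1,4-dioxygen pattern is a masked quinone, so ring B is introduced as 2,3-dichloro-5-methoxy-1,4-benzoquinone. The key step lets the ring-C catechol of a finished C/D/E dibenzofuran (other oxygens methylated; catechol released from a diphenylmethylene ketal just before) replace both chlorides, creating two C–O bonds and the dioxin ring at once.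

Key step: step 11

**Remarks**

- Assumption: the target has no stereocentre or stereoaxis, so no stereocontrol is needed and no enantiomer has to be selected.
- Labels: B1 carries the ring-A oxygen, B2 OH (OMe in the route), B3 H, B4 OH, B5 and B6 are the dioxin carbons (B5 next to B4, B6 next to B1). Rings C/D use dibenzofuran numbering; C1 is the bay carbon of ring C. In the target B5–O–C1 and B6–O–C2.
- Compounds 1, 6, 10 and 14 are taken as commercially available.

**Route**

Step 1
Reactants: 1 3,4-dihydroxy-5-methoxybenzaldehyde (5-hydroxyvanillin)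
Product: 2 7-methoxy-2,2-diphenyl-1,3-benzodioxole-5-carbaldehyde
Conditions: Ph2CCl2, K2CO3, MeCN, 60 °C
Reagents that add atoms: dichlorodiphenylmethane, ClC(Cl)(c1ccccc1)c1ccccc1
Why: Double O-alkylation of the catechol pair by the gem-dichloride (diphenylmethylene ketal formation) should tie back the two future dioxin oxygens while the third oxygen is already a methyl ether, so no selective demethylation is ever needed.

Step 2
Reactants: 2 7-methoxy-2,2-diphenyl-1,3-benzodioxole-5-carbaldehyde
Product: 4 7-methoxy-2,2-diphenyl-1,3-benzodioxol-5-ol, via aryl formate 3 (not isolated)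
Conditions: mCPBA, CH2Cl2, 0 °C → rt; then K2CO3 (cat.), MeOH, rt
Reagents that add atoms: meta-chloroperoxybenzoic acid, OOC(=O)c1cccc(Cl)c1
Why: Baeyer–Villiger (Dakin-type) oxidation, in which the electron-rich trioxygenated aryl group migrates to give the formate, followed by methanolysis, should deliver the phenol that becomes the furan oxygen.

Step 3
Reactants: 4 7-methoxy-2,2-diphenyl-1,3-benzodioxol-5-ol
Product: 5 4-bromo-7-methoxy-2,2-diphenyl-1,3-benzodioxol-5-ol
Conditions: NBS (1.0 equiv), CH2Cl2, −78 → 0 °C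
Reagents that add atoms: N-bromosuccinimide, BrN1C(=O)CCC1=O
Why: Electrophilic aromatic bromination ortho to the free phenol should occur at C4, which is next to the tied-back dioxole oxygen and para to the methoxy group, and not at C6, which is shielded by the in-plane methyl of the methoxy group.

Step 4
Reactants: 5 4-bromo-7-methoxy-2,2-diphenyl-1,3-benzodioxol-5-ol; 6 2-fluoro-4,6-dimethoxybenzaldehyde
Product: 7 2-[(4-bromo-7-methoxy-2,2-diphenyl-1,3-benzodioxol-5-yl)oxy]-4,6-dimethoxybenzaldehyde
Conditions: Cs2CO3, DMSO, 110 °C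
Reagents that add atoms: none
Why: Nucleophilic aromatic substitution (SNAr) of the fluoride ortho to the formyl group by the phenoxide should form the diaryl ether, with the aryl bromide and the ketal inert to carbonate.

Step 5
Reactants: 7 2-[(4-bromo-7-methoxy-2,2-diphenyl-1,3-benzodioxol-5-yl)oxy]-4,6-dimethoxybenzaldehyde
Product: 9 2-[(4-bromo-7-methoxy-2,2-diphenyl-1,3-benzodioxol-5-yl)oxy]-4,6-dimethoxyphenol, via aryl formate 8 (not isolated)
Conditions: mCPBA, CH2Cl2, 0 °C → rt; then K2CO3 (cat.), MeOH, rt
Reagents that add atoms: meta-chloroperoxybenzoic acid, OOC(=O)c1cccc(Cl)c1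
Why: Baeyer–Villiger (Dakin-type) oxidation of the 2,4,6-trioxygenated benzaldehyde (aryl migration strongly favoured) and formate methanolysis should turn the group that activated step 4 into the ring-D oxygen that will carry ring E.

Step 6
Reactants: 9 2-[(4-bromo-7-methoxy-2,2-diphenyl-1,3-benzodioxol-5-yl)oxy]-4,6-dimethoxyphenol; 10 3,5-dimethoxyphenylboronic acid
Product: 11 4-bromo-5-[2-(3,5-dimethoxyphenoxy)-3,5-dimethoxyphenoxy]-7-methoxy-2,2-diphenyl-1,3-benzodioxole
Conditions: Cu(OAc)2 (2 equiv), pyridine, 4 Å MS, CH2Cl2, air, rt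
Reagents that add atoms: none
Why: Chan–Lam O-arylation (Cu(II)-mediated oxidative coupling of phenol and arylboronic acid) should attach ring E at room temperature without touching the aryl bromide or the ketal.

Step 7
Reactants: 11 4-bromo-5-[2-(3,5-dimethoxyphenoxy)-3,5-dimethoxyphenoxy]-7-methoxy-2,2-diphenyl-1,3-benzodioxole
Product: 12 1,2-O-diphenylmethylene ketal of 6-(3,5-dimethoxyphenoxy)-3,7,9-trimethoxydibenzofuran-1,2-diol
Conditions: Pd(OAc)2 (10 mol %), PCy3·HBF4 (20 mol %), PivOH (30 mol %), K2CO3, DMA, 130 °C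
Reagents that add atoms: none
Why: Pd-catalysed intramolecular direct arylation (oxidative addition into C–Br, concerted metalation–deprotonation, reductive elimination) should close the dibenzofuran at the only C–H of ring D that is ortho to the ether oxygen.

Step 8
Reactants: 12 1,2-O-diphenylmethylene ketal of 6-(3,5-dimethoxyphenoxy)-3,7,9-trimethoxydibenzofuran-1,2-diol
Product: 13 6-(3,5-dimethoxyphenoxy)-3,7,9-trimethoxydibenzofuran-1,2-diol
Conditions: H2 (1 atm), 10% Pd/C, THF/MeOH, rt; used at once under Ar
Reagents that add atoms: none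
Why: Hydrogenolysis of the two doubly benzylic C–O bonds of the ketal should free the catechol under neutral conditions that leave methyl ethers, the diaryl ether and the furan untouched.

Step 9
Reactants: 14 3,4-dichloroanisole
Product: 17 2,3-dichloro-6-methoxyphenol, via aryllithium 15 (not isolated), via dimethyl arylboronate 16 (not isolated)
Conditions: n-BuLi, THF, −78 °C; B(OMe)3, −78 °C → rt; then AcOH, 30% H2O2, 0 °C → rt
Reagents that add atoms: hydrogen peroxide, OO; trimethyl borate, COB(OC)OC (atoms stay only in 16); n-butyllithium, [Li]CCCC (lithium stays only in 15)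
Why: Directed ortho-metalation at the C–H flanked by OMe and Cl, borylation and oxidative C–B to C–O conversion should place the hydroxyl unambiguously, which a second chlorination of methoxyhydroquinone (expected between OMe and OH) would not do.

Step 10
Reactants: 17 2,3-dichloro-6-methoxyphenol
Product: 18 2,3-dichloro-5-methoxy-1,4-benzoquinone
Conditions: (KSO3)2NO (2.2 equiv), KH2PO4, H2O/acetone, rt
Reagents that add atoms: potassium nitrosodisulfonate (Fremy's salt), [K+].[K+].[O]N(S(=O)(=O)[O-])S(=O)(=O)[O-]
Why: Teuber oxidation of a phenol with a free para position by the nitroxyl radical should give the p-quinone directly, with chlorines and methoxy group unchanged.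

Step 11
Reactants: 13 6-(3,5-dimethoxyphenoxy)-3,7,9-trimethoxydibenzofuran-1,2-diol; 18 2,3-dichloro-5-methoxy-1,4-benzoquinone
Product: 20 dioxin-fused methoxyquinone, via aryloxy chloroquinone 19 (not isolated)
Conditions: K2CO3 (2.5 equiv), degassed DMF, −20 °C → rt, Ar
Reagents that add atoms: none
Why: Carbonate should deprotonate the more acidic bay hydroxyl (C1–OH, meta to the furan oxygen and to the C3 methoxy group, whereas C2–OH is para to the furan oxygen), and this phenoxide adds to the chloro-carbon of 18 para to the methoxy-bearing carbon, which is β to the carbonyl that is not deactivated as a vinylogous ester, before chloride leaves to give 19. A second addition–elimination by the neighbouring C2 hydroxyl on the remaining chloro-carbon then forms the dioxin ring in a 6-endo-trig mode (both alkene carbons lie in the new ring). The closest known reaction type is the double nucleophilic vinylic substitution of catechols on 2,3-dihalo-1,4-quinones, which gives dioxin-fused quinones without metal. No stereocentre is formed. The step needs orientational selectivity (bay oxygen to B5, C2 oxygen to B6) and substitution in preference to electron transfer between catecholate and quinone. The first rests on the match of the most acidic hydroxyl with the most electrophilic chloro-carbon; the second on low temperature, exclusion of air and the reversibility of redox exchange, whereas substitution is irreversible.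

Step 12
Reactants: 20 dioxin-fused methoxyquinone
Product: 21 dioxin-fused hydroquinone (B1-OH and B4-OH)
Conditions: Na2S2O4, THF/H2O, rt, Ar
Reagents that add atoms: none
Why: Two-electron quinone reduction by dithionite should give the hydroquinone without affecting any ether.

Step 13
Reactants: 21 dioxin-fused hydroquinone (B1-OH and B4-OH)
Product: 22 B4-O-TBS ether of 21 (B1-OH free)
Conditions: TBSCl (1.05 equiv), imidazole, DMF, 0 °C
Reagents that add atoms: tert-butyldimethylsilyl chloride, CC(C)(C)[Si](C)(C)Cl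
Why: Sterically controlled O-silylation should select the B4 hydroxyl, which has one ortho hydrogen, over the B1 hydroxyl, which is flanked by the methoxy group and a dioxin oxygen.

Step 14
Reactants: 22 B4-O-TBS ether of 21 (B1-OH free); 10 3,5-dimethoxyphenylboronic acid
Product: 23 B1-O-(3,5-dimethoxyphenyl) B4-O-TBS octamethyl ether of the target
Conditions: Cu(OAc)2 (2 equiv), pyridine, 4 Å MS, CH2Cl2, air, rt
Reagents that add atoms: none
Why: Chan–Lam O-arylation of the remaining B1 phenol should install ring A at room temperature with silyl and methyl ethers intact.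

Step 15
Reactants: 23 B1-O-(3,5-dimethoxyphenyl) B4-O-TBS octamethyl ether of the target
Product: 24 Phlorofucofuroeckol A
Conditions: BBr3 (excess), CH2Cl2, −78 °C → rt; then H2O, 0 °C, Ar
Reagents that add atoms: none
Why: Lewis-acid ether cleavage by BBr3 (bromide attacks each O-methyl group by SN2, and the aryl silyl ether is cleaved in the same pot by Si–O exchange and HBr on work-up) should free all nine hydroxyls, while diaryl ether, dioxin and furan C–O bonds resist BBr3.

**Compound list**

1 | 3,4-dihydroxy-5-methoxybenzaldehyde (5-hydroxyvanillin) | COc1cc(C=O)cc(O)c1O | starting material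
2 | 7-methoxy-2,2-diphenyl-1,3-benzodioxole-5-carbaldehyde | COc1cc(C=O)cc2OC(c3ccccc3)(c3ccccc3)Oc12 | intermediate
3 | 7-methoxy-2,2-diphenyl-1,3-benzodioxol-5-yl formate | COc1cc(OC=O)cc2OC(c3ccccc3)(c3ccccc3)Oc12 | intermediate
4 | 7-methoxy-2,2-diphenyl-1,3-benzodioxol-5-ol | COc1cc(O)cc2OC(c3ccccc3)(c3ccccc3)Oc12 | intermediate
5 | 4-bromo-7-methoxy-2,2-diphenyl-1,3-benzodioxol-5-ol | COc1cc(O)c(Br)c2OC(c3ccccc3)(c3ccccc3)Oc12 | intermediate
6 | 2-fluoro-4,6-dimethoxybenzaldehyde | COc1cc(F)c(C=O)c(OC)c1 | starting material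
7 | 2-[(4-bromo-7-methoxy-2,2-diphenyl-1,3-benzodioxol-5-yl)oxy]-4,6-dimethoxybenzaldehyde | COc1cc(Oc2cc(OC)c3OC(c4ccccc4)(c4ccccc4)Oc3c2Br)c(C=O)c(OC)c1 | intermediate
8 | 2-[(4-bromo-7-methoxy-2,2-diphenyl-1,3-benzodioxol-5-yl)oxy]-4,6-dimethoxyphenyl formate | COc1cc(Oc2cc(OC)c3OC(c4ccccc4)(c4ccccc4)Oc3c2Br)c(OC=O)c(OC)c1 | intermediate
9 | 2-[(4-bromo-7-methoxy-2,2-diphenyl-1,3-benzodioxol-5-yl)oxy]-4,6-dimethoxyphenol | COc1cc(Oc2cc(OC)c3OC(c4ccccc4)(c4ccccc4)Oc3c2Br)c(O)c(OC)c1 | intermediate
10 | 3,5-dimethoxyphenylboronic acid | COc1cc(OC)cc(B(O)O)c1 | starting material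
11 | 4-bromo-5-[2-(3,5-dimethoxyphenoxy)-3,5-dimethoxyphenoxy]-7-methoxy-2,2-diphenyl-1,3-benzodioxole | COc1cc(Oc2cc(OC)c3OC(c4ccccc4)(c4ccccc4)Oc3c2Br)c(Oc2cc(OC)cc(OC)c2)c(OC)c1 | intermediate
12 | 1,2-O-diphenylmethylene ketal of 6-(3,5-dimethoxyphenoxy)-3,7,9-trimethoxydibenzofuran-1,2-diol | COc1cc2oc3c(Oc4cc(OC)cc(OC)c4)c(OC)cc(OC)c3c2c2OC(c4ccccc4)(c4ccccc4)Oc12 | intermediate
13 | 6-(3,5-dimethoxyphenoxy)-3,7,9-trimethoxydibenzofuran-1,2-diol (D/E-ring dibenzofuran catechol) | COc1cc2oc3c(Oc4cc(OC)cc(OC)c4)c(OC)cc(OC)c3c2c(O)c1O | intermediate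
14 | 3,4-dichloroanisole | COc1ccc(Cl)c(Cl)c1 | starting material
15 | (2,3-dichloro-6-methoxyphenyl)lithium | [Li]c1c(OC)ccc(Cl)c1Cl | intermediate
16 | dimethyl (2,3-dichloro-6-methoxyphenyl)boronate | COB(OC)c1c(OC)ccc(Cl)c1Cl | intermediate
17 | 2,3-dichloro-6-methoxyphenol | COc1ccc(Cl)c(Cl)c1O | intermediate
18 | 2,3-dichloro-5-methoxy-1,4-benzoquinone | COC1=CC(=O)C(Cl)=C(Cl)C1=O | intermediate
19 | 2-aryloxy-3-chloro-5-methoxy-1,4-benzoquinone, aryloxy = bay (C1) oxygen of 13, C2-OH free | COC1=CC(=O)C(Oc2c(O)c(OC)cc3oc4c(Oc5cc(OC)cc(OC)c5)c(OC)cc(OC)c4c23)=C(Cl)C1=O | intermediate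
20 | dioxin-fused methoxyquinone: ring B a 2-methoxy-1,4-benzoquinone (C=O at B1 and B4), B5–O–C1 (bay) and B6–O–C2 of the 6-(3,5-dimethoxyphenoxy)-3,7,9-trimethoxydibenzofuran | COC1=CC(=O)C2=C(C1=O)Oc1c(OC)cc3oc4c(Oc5cc(OC)cc(OC)c5)c(OC)cc(OC)c4c3c1O2 | intermediate
21 | dioxin-fused hydroquinone (B1-OH, B4-OH, B2-OMe) | COc1cc(O)c2c(c1O)Oc1c(OC)cc3oc4c(Oc5cc(OC)cc(OC)c5)c(OC)cc(OC)c4c3c1O2 | intermediate
22 | B4-O-tert-butyldimethylsilyl ether of 21 (B1-OH free) | COc1cc(O[Si](C)(C)C(C)(C)C)c2c(c1O)Oc1c(OC)cc3oc4c(Oc5cc(OC)cc(OC)c5)c(OC)cc(OC)c4c3c1O2 | intermediate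
23 | B1-O-(3,5-dimethoxyphenyl) B4-O-TBS octamethyl ether of the target | COc1cc(O[Si](C)(C)C(C)(C)C)c2c(c1Oc1cc(OC)cc(OC)c1)Oc1c(OC)cc3oc4c(Oc5cc(OC)cc(OC)c5)c(OC)cc(OC)c4c3c1O2 | intermediate
24 | Phlorofucofuroeckol A | Oc1cc(O)cc(Oc2c(O)cc(O)c3c2Oc2c(O)cc4oc5c(Oc6cc(O)cc(O)c6)c(O)cc(O)c5c4c2O3)c1 | target

**Summary**

Total step count: 15.
Longest linear sequence: 13 steps (steps 1–8 and 11–15); steps 9–10 form the convergent quinone branch.

**Steps most likely to fail**

Step 11. The two C–O bond formations may occur in the reversed orientation, or electron transfer between catecholate and haloquinone may outrun substitution. The fallback makes the two bonds in separate, orientation-locked events. It sets out from 13, which is silylated at the less hindered non-bay hydroxyl (TBSCl, imidazole, DMF, 0 °C; a silyl group on the bay oxygen would migrate to the neighbouring one) to give the C2-O-TBS mono-ether of the catechol F1. Its only free phenol, the bay one, displaces the more reactive chloride of 18 (K2CO3, MeCN, 0 °C) to give the silylated aryloxy chloroquinone F2. Fluoride (CsF, DMF, 0 °C → rt) then removes the silyl group and the liberated phenoxide closes the dioxin through 19, returning to the route at 20. A catechol mono-ether cannot be oxidised to an o-quinone, so the redox pathway is closed as well.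

Step 14. Copper-mediated aryl transfer to the di-ortho-substituted, electron-rich B1 phenol may be slow, allowing oxidative degradation of the hydroquinone mono-ether by Cu(II)/air. The fallback replaces the oxidative copper coupling by metal-free arylation with an aryl-λ3-iodane. It sets out from 22, which is treated with (3,5-dimethoxyphenyl)(2,4,6-trimethoxyphenyl)iodonium tosylate F3 and K2CO3 in toluene at rt to 50 °C. F3 is prepared in one pot from 1-iodo-3,5-dimethoxybenzene with mCPBA and TsOH·H2O in MeCN, then 1,3,5-trimethoxybenzene. The trimethoxyphenyl group acts as the non-transferred ligand, so the 3,5-dimethoxyphenyl group should be delivered to oxygen, returning to the route at 23.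

Step 3. Bromination may show poor site selectivity between the two ortho positions of phenol 4, or over-brominate. The fallback forgoes the halide and forms the biaryl bond by double C–H activation. It sets out from 4, which undergoes the same SNAr with 6 (Cs2CO3, DMSO, 110 °C) to give 2-[(7-methoxy-2,2-diphenyl-1,3-benzodioxol-5-yl)oxy]-4,6-dimethoxybenzaldehyde F4. Baeyer–Villiger oxidation through the corresponding aryl formate F5 (not isolated) gives 2-[(7-methoxy-2,2-diphenyl-1,3-benzodioxol-5-yl)oxy]-4,6-dimethoxyphenol F6, and Chan–Lam coupling with 10 gives 5-[2-(3,5-dimethoxyphenoxy)-3,5-dimethoxyphenoxy]-7-methoxy-2,2-diphenyl-1,3-benzodioxole F7. Pd(II)-catalysed oxidative cyclisation of this diaryl ether (Pd(OAc)2, PivOH, K2CO3, air, 120 °C) should palladate ring C at the C–H next to the dioxole oxygen, the usual preferred site for concerted metalation–deprotonation, and ring D at its only ortho C–H, returning to the route at 12.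

**Further compounds**

F1 | step 11 | C2-O-TBS mono-ether of catechol 13 (bay C1-OH free) | COc1cc2oc3c(Oc4cc(OC)cc(OC)c4)c(OC)cc(OC)c3c2c(O)c1O[Si](C)(C)C(C)(C)C
F2 | step 11 | 2-aryloxy-3-chloro-5-methoxy-1,4-benzoquinone, aryloxy = bay oxygen of F1 (C2-O-TBS) | COC1=CC(=O)C(Oc2c(O[Si](C)(C)C(C)(C)C)c(OC)cc3oc4c(Oc5cc(OC)cc(OC)c5)c(OC)cc(OC)c4c23)=C(Cl)C1=O
F3 | step 14 | (3,5-dimethoxyphenyl)(2,4,6-trimethoxyphenyl)iodonium tosylate | COc1cc(OC)cc([I+]c2c(OC)cc(OC)cc2OC)c1.Cc1ccc(S(=O)(=O)[O-])cc1
F4 | step 3 | 2-[(7-methoxy-2,2-diphenyl-1,3-benzodioxol-5-yl)oxy]-4,6-dimethoxybenzaldehyde | COc1cc(Oc2cc(OC)c3OC(c4ccccc4)(c4ccccc4)Oc3c2)c(C=O)c(OC)c1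
F5 | step 3 | 2-[(7-methoxy-2,2-diphenyl-1,3-benzodioxol-5-yl)oxy]-4,6-dimethoxyphenyl formate | COc1cc(Oc2cc(OC)c3OC(c4ccccc4)(c4ccccc4)Oc3c2)c(OC=O)c(OC)c1
F6 | step 3 | 2-[(7-methoxy-2,2-diphenyl-1,3-benzodioxol-5-yl)oxy]-4,6-dimethoxyphenol | COc1cc(Oc2cc(OC)c3OC(c4ccccc4)(c4ccccc4)Oc3c2)c(O)c(OC)c1
F7 | step 3 | 5-[2-(3,5-dimethoxyphenoxy)-3,5-dimethoxyphenoxy]-7-methoxy-2,2-diphenyl-1,3-benzodioxole | COc1cc(Oc2cc(OC)c3OC(c4ccccc4)(c4ccccc4)Oc3c2)c(Oc2cc(OC)cc(OC)c2)c(OC)c1
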